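## Retrosynthetic overview
1. Cut the methylene bridge last. The chromene half reacts as its ortho-quinone methide (made from the phenol, CH2O and Me2NH), and the dienone half reacts as the enol nucleophile.
2. Cut the C–CH3 bond at the quaternary centre of the dienone half. The ring carbon acts as an enolonium equivalent (the phenol bound through oxygen to a chiral trivalent-iodine reagent) and the methyl group comes from Me2Zn. This dearomatisation sets the only stereocentre.
3. The phenol for that step comes from phloroacetophenone. It is brominated once, to mask the free ring CH (the bromine is lost again in the quench), and then C-geranylated with geranyl bromide, which brings in the E-olefin.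
4. The chromene half comes from phloroglucinol and hexanoyl chloride (Friedel-Crafts), followed by prenal (condensation and oxa-6π closure).
5. Ring order: both carbocycles are bought as arenes, the pyran ring is the only ring formed, and one arene is dearomatised in the key step.

Assumption: the beta-triketone units are drawn in the tautomer of the given SMILES, and the route is written for the iodane enantiomer that gives the (R)-centre; the first run shows which one that is.

## Route

Step 1
Reactants: 1 1-(2,4,6-trihydroxyphenyl)ethan-1-one (phloroacetophenone)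
Product: 2 1-(3-bromo-2,4,6-trihydroxyphenyl)ethan-1-one
Conditions: NBS (1.0 equiv), MeCN, −20 → 0 °C
Reagents that add atoms: N-bromosuccinimide, O=C1CCC(=O)N1Br
Why: Electrophilic aromatic bromination of the very electron-rich ring stops at the monobromide with one equivalent of NBS in the cold, and the bromine masks the ring CH that would otherwise be geranylated twice and would bind the iodine reagent through carbon in the dearomatisation.

Step 2
Reactants: 2 1-(3-bromo-2,4,6-trihydroxyphenyl)ethan-1-one; 3 geranyl bromide, (2E)-1-bromo-3,7-dimethylocta-2,6-diene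
Product: 4 1-{3-bromo-5-[(2E)-3,7-dimethylocta-2,6-dien-1-yl]-2,4,6-trihydroxyphenyl}ethan-1-one
Conditions: KOH (1.05 equiv), MeOH, 0 °C → rt
Reagents that add atoms: none
Why: C-alkylation of the ambident phloroglucinol phenolate (SN2 on the primary allylic bromide, favoured over O-alkylation in a protic solvent) takes place at the only ring CH left, and the E-olefin of 3 is carried over unchanged.

Step 3
Reactants: 5 2,2'-[(2-iodo-1,3-phenylene)bis(oxy)]bis[N-(2,4,6-trimethylphenyl)propanamide]
Product: 6 2,2'-{[2-(diacetoxyiodo)-1,3-phenylene]bis(oxy)}bis[N-(2,4,6-trimethylphenyl)propanamide]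
Conditions: AcOOH (about 35 % in AcOH, 1.5 equiv), AcOH, 30 °C; precipitate with water, dry
Reagents that add atoms: peracetic acid, CC(=O)OO; acetic acid, CC(=O)O
Why: Peracid oxidation of an aryl iodide to the (diacetoxyiodo)arene is the standard preparation of PhI(OAc)2-type reagents and does not touch the two lactamide stereocentres.

Step 4
Reactants: 4 1-{3-bromo-5-[(2E)-3,7-dimethylocta-2,6-dien-1-yl]-2,4,6-trihydroxyphenyl}ethan-1-one; 6 chiral (diacetoxyiodo)arene
Product: 9 (4R)-2-acetyl-4-[(2E)-3,7-dimethylocta-2,6-dien-1-yl]-3,5-dihydroxy-4-methylcyclohexa-2,5-dien-1-one, via O-bound iodane enolonium species 7 (not isolated), via bromo dienone 8 (not isolated)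
Conditions: Me2Zn (4.0 equiv, toluene solution), CH2Cl2, −78 °C, 20 min; 6 (1.1 equiv, whichever enantiomer leads to (4R)-9) in CH2Cl2 added over 30 min, −78 → −40 °C; then aq Na2SO3/AcOH buffer (pH 4–5), 0 °C → rt
Reagents that add atoms: dimethylzinc, C[Zn]C
Why: Proposed new method: the zinc phenolate of 4 displaces one acetate of 6 at the only unchelated oxygen (O-4) to give 7, an oxygen-bound trivalent-iodine enolate that acts as an enolonium equivalent and makes the normally nucleophilic ring carbons electrophilic; of these carbons only C-5 carries a cation-stabilising alkyl group (C-1 bears acetyl, C-3 bromine), so the methyl of Me2Zn attacks there in an SN2'-type displacement of iodoarene 5, and because 5 is still bound next to the reacting carbon its two lactamide arms shield one ring face and set the quaternary centre by reagent control; the vinylogous alpha-bromo diketone 8 then gives up its positive bromine to sulfite in the quench; the closest known reaction types are the oxidative umpolung alpha-alkylation of 2-substituted 1,3-dicarbonyl compounds with dialkylzincs and PhI(OAc)2-type reagents, the dearomatising addition of carbon nucleophiles to phenols under PhI(OAc)2, and enantioselective dearomatisations with lactate-derived chiral aryl iodanes.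

Step 5
Reactants: 10 phloroglucinol (benzene-1,3,5-triol); 11 hexanoyl chloride
Product: 12 1-(2,4,6-trihydroxyphenyl)hexan-1-one
Conditions: AlCl3 (3.5 equiv), CH2Cl2/MeNO2, 0 → 40 °C; ice/1 M HCl
Reagents that add atoms: none
Why: Friedel-Crafts acylation stops after one acyl group because the chelated aryl ketone is strongly deactivated.

Step 6
Reactants: 12 1-(2,4,6-trihydroxyphenyl)hexan-1-one; 13 3-methylbut-2-enal (prenal)
Product: 15 1-(5,7-dihydroxy-2,2-dimethyl-2H-chromen-8-yl)hexan-1-one, via dienyl quinone methide 14 (not isolated)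
Conditions: 13 (1.2 equiv), ethylenediammonium diacetate (10 mol %), toluene, 110 °C
Reagents that add atoms: none
Why: Knoevenagel-type condensation of iminium-activated prenal at a ring CH gives 14, which closes by oxa-6π electrocyclisation; closure through the oxygen next to the acyl group should give the 8-acyl chromene as the main isomer, and the 6-acyl isomer is removed by chromatography.

Step 7
Reactants: 15 1-(5,7-dihydroxy-2,2-dimethyl-2H-chromen-8-yl)hexan-1-one; 9 (4R)-2-acetyl-4-[(2E)-3,7-dimethylocta-2,6-dien-1-yl]-3,5-dihydroxy-4-methylcyclohexa-2,5-dien-1-one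
Product: 18 (4R)-2-acetyl-6-[(8-hexanoyl-5,7-dihydroxy-2,2-dimethyl-2H-chromen-6-yl)methyl]-4-[(2E)-3,7-dimethylocta-2,6-dien-1-yl]-3,5-dihydroxy-4-methylcyclohexa-2,5-dien-1-one (target), via Mannich base 16 (not isolated), via ortho-quinone methide 17 (not isolated)
Conditions: 15, aq CH2O (37 %, 1.0 equiv), aq Me2NH (40 %, 1.05 equiv), EtOH, rt, 3 h; then 9 (1.0 equiv), 75 °C, 6 h
Reagents that add atoms: formaldehyde, C=O; dimethylamine, CNC (its atoms stay only in 16 and leave again)
Why: A Mannich reaction at the only free ring carbon of 15 gives 16, the acidic enol 9 protonates its amine, thermal loss of dimethylamine gives 17, and Michael addition of 9 through its only ring CH closes the bridge without touching the quaternary centre.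

## Compound list
1 | 1-(2,4,6-trihydroxyphenyl)ethan-1-one | CC(=O)c1c(O)cc(O)cc1O | starting material
2 | 1-(3-bromo-2,4,6-trihydroxyphenyl)ethan-1-one | CC(=O)c1c(O)cc(O)c(Br)c1O | intermediate
3 | geranyl bromide | CC(C)=CCC/C(C)=C/CBr | starting material
4 | 1-{3-bromo-5-[(2E)-3,7-dimethylocta-2,6-dien-1-yl]-2,4,6-trihydroxyphenyl}ethan-1-one | CC(=O)c1c(O)c(Br)c(O)c(C/C=C(\C)CCC=C(C)C)c1O | intermediate
5 | 2-iodo-1,3-bis[1-(mesitylcarbamoyl)ethoxy]benzene (catalogue chiral iodoarene, C2-symmetric, one enantiomer, recovered after step 4; the SMILES of 5, 6 and 7 omit its configuration) | Ic1c(OC(C)C(=O)Nc2c(C)cc(C)cc2C)cccc1OC(C)C(=O)Nc1c(C)cc(C)cc1C | starting material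
6 | 2-(diacetoxyiodo)-1,3-bis[1-(mesitylcarbamoyl)ethoxy]benzene | CC(=O)OI(OC(C)=O)c1c(OC(C)C(=O)Nc2c(C)cc(C)cc2C)cccc1OC(C)C(=O)Nc1c(C)cc(C)cc1C | intermediate
7 | O-4 aryl(acetoxy)iodanyl derivative of 4 (enolonium equivalent, drawn without zinc) | CC(=O)c1c(O)c(Br)c(OI(OC(C)=O)c2c(OC(C)C(=O)Nc3c(C)cc(C)cc3C)cccc2OC(C)C(=O)Nc2c(C)cc(C)cc2C)c(C/C=C(\C)CCC=C(C)C)c1O | intermediate (not isolated)
8 | (4S)-2-acetyl-6-bromo-4-[(2E)-3,7-dimethylocta-2,6-dien-1-yl]-3,5-dihydroxy-4-methylcyclohexa-2,5-dien-1-one (same spatial arrangement as 9; the descriptor changes only because bromine raises one ring branch in priority) | O=C1C(Br)=C(O)[C@@](C)(C/C=C(\C)CCC=C(C)C)C(O)=C1C(C)=O | intermediate (not isolated)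
9 | (4R)-2-acetyl-4-[(2E)-3,7-dimethylocta-2,6-dien-1-yl]-3,5-dihydroxy-4-methylcyclohexa-2,5-dien-1-one | O=C1C=C(O)[C@@](C)(C/C=C(\C)CCC=C(C)C)C(O)=C1C(C)=O | intermediate
10 | phloroglucinol | Oc1cc(O)cc(O)c1 | starting material
11 | hexanoyl chloride | CCCCCC(=O)Cl | starting material
12 | 1-(2,4,6-trihydroxyphenyl)hexan-1-one | CCCCCC(=O)c1c(O)cc(O)cc1O | intermediate
13 | 3-methylbut-2-enal | CC(C)=CC=O | starting material
14 | 2-hexanoyl-3,5-dihydroxy-6-(3-methylbut-2-en-1-ylidene)cyclohexa-2,4-dien-1-one | CCCCCC(=O)C1=C(O)C=C(O)C(=CC=C(C)C)C1=O | intermediate (not isolated)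
15 | 1-(5,7-dihydroxy-2,2-dimethyl-2H-chromen-8-yl)hexan-1-one | CCCCCC(=O)c1c(O)cc(O)c2c1OC(C)(C)C=C2 | intermediate
16 | 1-{6-[(dimethylamino)methyl]-5,7-dihydroxy-2,2-dimethyl-2H-chromen-8-yl}hexan-1-one | CCCCCC(=O)c1c(O)c(CN(C)C)c(O)c2c1OC(C)(C)C=C2 | intermediate (not isolated)
17 | 8-hexanoyl-7-hydroxy-2,2-dimethyl-6-methylidene-2H-chromen-5(6H)-one | CCCCCC(=O)C1=C(O)C(=C)C(=O)C2=C1OC(C)(C)C=C2 | intermediate (not isolated)
18 | target, (4R) | CCCCCC(=O)c1c(O)c(CC2=C(O)[C@@](C)(C/C=C(\C)CCC=C(C)C)C(O)=C(C(C)=O)C2=O)c(O)c2c1OC(C)(C)C=C2 | target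

## Step count and risks
Total step count: 7. Longest linear sequence: 4 steps (1 → 2 → 4 → 7). The side branches are step 3 (the reagent) and steps 5 and 6 (the chromene half).

**Most likely to fail, in order:**

**1. Step 4.**
- Me2Zn may consume 6 directly.
- The enolonium species may lose an allylic proton of the geranyl CH2, giving a vinyl quinone methide and then a chromene.
- Methyl may enter at the bromine-bearing carbon.
- The level and sense of enantioselectivity are untested.
- Fallback, setting out from 4 and using ordinary polarity followed by resolution. MeI and NaOMe in MeOH at 0 °C methylate the phenolate at the geranyl-bearing carbon, because bromine blocks the other site, and give racemic 2-acetyl-6-bromo-4-geranyl-3,5-dihydroxy-4-methylcyclohexa-2,5-dien-1-one F1. Aqueous Na2SO3 removes the bromine to give racemic 2-acetyl-4-geranyl-3,5-dihydroxy-4-methylcyclohexa-2,5-dien-1-one F2. Preparative chiral SFC separates 9 from the (4S)-enantiomer F3, and the route is rejoined at 9.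

**2. Step 6.**
- The ratio of 8-acyl to 6-acyl chromene may be poor, and a second chromene ring may form.
- Fallback, setting out from 12 and fixing the regiochemistry with a blocking group. TBSCl and imidazole in DMF silylate only the para hydroxyl, the one not hydrogen-bonded to the ketone, giving 1-{4-[(tert-butyldimethylsilyl)oxy]-2,6-dihydroxyphenyl}hexan-1-one F4. Condensation with prenal can then close only through an oxygen next to the ketone, giving 1-{5-[(tert-butyldimethylsilyl)oxy]-7-hydroxy-2,2-dimethyl-2H-chromen-8-yl}hexan-1-one F5. Bu4NF in THF frees the phenol, and the route is rejoined at 15.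

**3. Step 7.**
- Residual formaldehyde or reversible bridge cleavage may give the two symmetrical dimers beside 18.
- Fallback, setting out from 15 and avoiding free formaldehyde altogether. Vilsmeier-Haack formylation (POCl3, DMF, 0 °C, then water) gives 8-hexanoyl-5,7-dihydroxy-2,2-dimethyl-2H-chromene-6-carbaldehyde F6. Three-component reductive alkylation with 9, L-proline (20 mol %) and the Hantzsch ester in CH2Cl2 passes through the Knoevenagel alkylidene trione F7, which is reduced in the flask by conjugate hydride transfer. This arrives directly at 18.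

Further compounds
F1 | step 4 | racemic 2-acetyl-6-bromo-4-geranyl-3,5-dihydroxy-4-methylcyclohexa-2,5-dien-1-one | O=C1C(Br)=C(O)C(C)(C/C=C(\C)CCC=C(C)C)C(O)=C1C(C)=O
F2 | step 4 | racemic 2-acetyl-4-geranyl-3,5-dihydroxy-4-methylcyclohexa-2,5-dien-1-one | O=C1C=C(O)C(C)(C/C=C(\C)CCC=C(C)C)C(O)=C1C(C)=O
F3 | step 4 | (4S)-2-acetyl-4-geranyl-3,5-dihydroxy-4-methylcyclohexa-2,5-dien-1-one | O=C1C=C(O)[C@](C)(C/C=C(\C)CCC=C(C)C)C(O)=C1C(C)=O
F4 | step 6 | 1-{4-[(tert-butyldimethylsilyl)oxy]-2,6-dihydroxyphenyl}hexan-1-one | CCCCCC(=O)c1c(O)cc(O[Si](C)(C)C(C)(C)C)cc1O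
F5 | step 6 | 1-{5-[(tert-butyldimethylsilyl)oxy]-7-hydroxy-2,2-dimethyl-2H-chromen-8-yl}hexan-1-one | CCCCCC(=O)c1c(O)cc(O[Si](C)(C)C(C)(C)C)c2c1OC(C)(C)C=C2
F6 | step 7 | 8-hexanoyl-5,7-dihydroxy-2,2-dimethyl-2H-chromene-6-carbaldehyde | CCCCCC(=O)c1c(O)c(C=O)c(O)c2c1OC(C)(C)C=C2
F7 | step 7 | Knoevenagel alkylidene trione from F6 and 9 | CCCCCC(=O)c1c(O)c(C=C2C(=O)C(C(C)=O)=C(O)[C@](C)(C/C=C(\C)CCC=C(C)C)C2=O)c(O)c2c1OC(C)(C)C=C2
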